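**Remark on the chemistry:** diketone 8 is drawn open-chain, although it should sit largely as its cyclic hemiketal; both forms give the same flavone.

## Analysis of the target

The target is a flavone (rings A and C fused, ring B on C2) with no stereocentre, so the whole problem is one of regiochemistry and functional-group tolerance. Ring A is fully substituted apart from C8: a chelated hydroxyl on C5, a 3-methyl-2-oxobutyl chain on C6 and a methyl ether on C7. Ring C carries a prenyl group on C3, and ring B is a free resorcinol (2',4'-dihydroxy). The sensitive groups are the prenyl alkene (acid, oxidants, electrophiles), the C5 hydroxyl/C6 ketone pair (which can condense to a furan in strong acid) and the acid-labile relationship between the 2'-hydroxyl and the C3 chain. The hard part is placing the carbon chain on C6 and not on C8, next to a phenol that must end up free while the C7 oxygen is methylated. The feature the route rests on is that the C6 chain is ortho to the C5 oxygen and carries its carbonyl on the second carbon: CH2–C(=O)–CH(CH3)2 is the hydrolysed form of CH2–C(OSi)=C(CH3)2. That enol ether is exactly what an allyl transposition from the C5 oxygen to C6 would leave behind, if the migrating unit is the silyl enol ether of an α-aryloxy ketone.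

## Retrosynthetic reasoning

**16 to 14.** The isopropyl ketone and the two ring B phenols are unmasked together. The ketone is taken back to its tetrasubstituted silyl enol ether and the phenols to methoxymethyl ethers, so one mild acid treatment finishes the synthesis and nothing has to be oxidised or reduced in the presence of the prenyl group.

**14 to 12 (key disconnection).** The C6–CH2 bond is cut and the chain is reconnected through its dimethyl-substituted carbon to the C5 oxygen. Forward, this is a [3,3] shift of the ether 12 through dienone 13. This bond is chosen because the C5 oxygen can only deliver to C6 (its other ortho carbon is the ring fusion C4a), so the C6/C8 problem is solved by construction and the C5 hydroxyl is released at the same time. The forward reaction must outrun fragmentation of the tertiary ether and must keep the new enol ether intact.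

**12 to 11 to 9 + 10.** The silyl enol ether is traced to methyl ketone 11, which can enolise in one direction only because its other α-carbon is quaternary. The tertiary ether C–O bond is then cut to give the 5-hydroxyflavone 9 and the bromoketone 10. At this stage the 5-hydroxyl is the only free hydroxyl, so no selectivity question arises; the forward step has to overcome the hindrance of a chelated phenoxide and a tertiary electrophile.

**9 to 8.** Ring C is opened at the O1–C2 bond to the 1,3-diketone 8. Ring A of 8 has two equivalent hydroxyls flanking the ketone, so either closes to the same flavone and the spectator becomes the 5-hydroxyl; no protecting group is needed on ring A.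

**8 to 6 + 3 (through 7).** The bond between the prenyl-bearing carbon and the ring B carbonyl is cut, leading to the prenylated ketone 6 and the acid 3, activated as its imidazolide 7. Putting the prenyl group on the ketone first avoids a later competition between carbon and phenolic oxygen alkylation of a diketone.

**6 to 4 + 5.** The prenyl group is removed from the α-carbon of 6, leading to the symmetrical acetophenone 4 and the bromide 5; forward, this is a polyanion C-alkylation.

**3 to 2 to 1.** The acid 3 comes from the resorcylic acid 1 by exhaustive methoxymethylation to 2 and hydrolysis of the ester.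

## Alternatives that were turned down

**Alternative 1: ring B by Diels–Alder.** Ring B is disconnected at C1'–C2' and C5'–C6' to a 2-ethynylchromone A1 and the bis-silyl dienol ether A2. Forward, a [4+2] cycloaddition followed by loss of methanol and the silyl groups would give the resorcinol ring directly in A3. In its favour, ring B appears with free hydroxyls in the right positions and no ring B protecting groups are needed; on this point it is stronger than the chosen route, which spends two steps on methoxymethyl ethers. Against it:
- The alkyne of A1 is only vinylogously activated by an electron-rich pyrone, so the cycloaddition would compete with decomposition of A2.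
- Ring A of A1 must already carry the C6 chain in the right place, which is the real difficulty of the target and is left unsolved.
- A3 still carries a C5 methyl ether and a ketal, so a selective peri demethylation and an acidic ketal cleavage follow, both in the presence of the prenyl group.

The chosen route instead uses its key step to make the C6–carbon bond with built-in regiocontrol and reaches the target in fewer steps.

**Alternative 2: ring A by Danheiser benzannulation.** Ring A is disconnected at C4a–C5, C5–C6 and C7–C8 to the pyranonyl diazoketone A4 and the siloxyalkyne A5. Forward, Wolff rearrangement gives a vinylketene, [2+2] addition to A5, four-electron ring opening and six-electron closure would give A6 with the C5 hydroxyl free. In its favour, every ring A substituent is fixed by the partners, so regiocontrol equals that of the chosen route, and the reaction class is established, whereas the chosen key step is untested. Against it: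
- Both partners are elaborate: A4 needs a trisubstituted pyranone with a diazoacetyl group, and A5 needs a functionalised ynol silyl ether.
- The ketene must engage a double bond that is part of a vinylogous ester.
- The C7 silyl ether of A6 must afterwards be exchanged for methyl, and the ketal and methoxymethyl groups still have to be removed.

The step count would be roughly double. The chosen route offers a symmetrical commercial acetophenone, a short sequence and a single final deprotection in exchange for the higher risk of its key step.

**Alternative 3: intramolecular ester Wittig.** The C2=C3 double bond is disconnected to the acylphosphorane A7, whose ylide carbon already bears the prenyl group. Heating would add the ylide to the neighbouring aryl ester and expel triphenylphosphine oxide to give A8. In its favour, the ring closure is known, neutral and needs no dehydration step, which in the chosen route endangers the methoxymethyl ethers; on precedent for the key step it is clearly stronger. Against it: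
- A stabilised, fully substituted ylide must attack an electron-rich, hindered ester.
- A7 requires a ring A ketone that already carries the C6 chain regiospecifically, so the strategic bond of the target is not addressed by the key step.
- A8 has a C5 methyl ether that must be cleaved selectively, and a ketal.

The chosen route is shorter and puts its one uncertain step on the bond that actually defines the problem.

Key step: step 8

## Route

**Step 1**
Reactants: 1 2,4-dihydroxybenzoic acid
Product: 2 methoxymethyl 2,4-bis(methoxymethoxy)benzoate
Conditions: NaH (3.3 equiv), chloromethyl methyl ether (3.5 equiv), DMF, 0 °C → rt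
Reagents that add atoms: chloromethyl methyl ether, COCCl
Why: Exhaustive Williamson-type O-alkylation of the trisodium salt; NaH is used because the 2-hydroxyl is hydrogen-bonded to the carboxyl group, and alkylation of the carboxylate is harmless because the ester is cleaved in step 2.

**Step 2**
Reactants: 2 methoxymethyl 2,4-bis(methoxymethoxy)benzoate
Product: 3 2,4-bis(methoxymethoxy)benzoic acid
Conditions: LiOH (3 equiv), THF/MeOH/H2O, rt; then 0.5 M HCl to pH 4, 0 °C
Reagents that add atoms: lithium hydroxide, [Li+].[OH-]
Why: Ester saponification by acyl–oxygen cleavage; aryl methoxymethyl ethers are inert to hydroxide and should survive a brief, cold, weakly acidic work-up.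

**Step 3**
Reactants: 4 1-(2,6-dihydroxy-4-methoxyphenyl)ethanone; 5 1-bromo-3-methylbut-2-ene
Product: 6 1-(2,6-dihydroxy-4-methoxyphenyl)-5-methylhex-4-en-1-one
Conditions: LiN(SiMe3)2 (3.3 equiv), THF, −78 → −20 °C; then 5 (1.0 equiv), −78 → 0 °C; aq NH4Cl
Reagents that add atoms: none
Why: Alkylation of a ketone polyanion: the bis-phenoxide enolate should react with the allylic bromide at the enolate carbon (SN2), since lithium phenoxides are poor nucleophiles in THF, and one equivalent of bromide limits double alkylation.

**Step 4**
Reactants: 6 1-(2,6-dihydroxy-4-methoxyphenyl)-5-methylhex-4-en-1-one; 3 2,4-bis(methoxymethoxy)benzoic acid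
Product: 8 1-[2,4-bis(methoxymethoxy)phenyl]-3-(2,6-dihydroxy-4-methoxyphenyl)-2-(3-methylbut-2-enyl)propane-1,3-dione (racemic), via acyl imidazolide 7 (not isolated)
Conditions: (a) 3, 1,1'-carbonyldiimidazole (1.05 equiv), THF, rt; (b) 6, LiN(SiMe3)2 (5.2 equiv), THF, −78 °C, then the solution of 7, −78 °C → rt; AcOH quench
Reagents that add atoms: none
Why: Crossed Claisen-type C-acylation of the ketone polyanion by an acyl imidazolide; any acylation on a phenoxide oxygen is funnelled to the same diketonate by an in-flask Baker–Venkataraman acyl shift, and neutral activation of the acid spares the methoxymethyl ethers. The new stereocentre is racemic and disappears in step 5.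

**Step 5**
Reactants: 8 1-[2,4-bis(methoxymethoxy)phenyl]-3-(2,6-dihydroxy-4-methoxyphenyl)-2-(3-methylbut-2-enyl)propane-1,3-dione
Product: 9 2-[2,4-bis(methoxymethoxy)phenyl]-5-hydroxy-7-methoxy-3-(3-methylbut-2-enyl)chromen-4-one
Conditions: NaOAc, AcOH, 80 °C
Reagents that add atoms: none
Why: Cyclodehydration of an o-hydroxyaryl 1,3-diketone through its 2-hydroxyflavanone hemiketal; the two ring A hydroxyls are equivalent, so one flavone results and the unused hydroxyl becomes the chelated 5-hydroxyl. Buffered acetic acid should be too weak to cleave aryl methoxymethyl ethers or protonate the prenyl alkene, and the blocked 2'-oxygen cannot close the ring from the ring B side.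

**Step 6**
Reactants: 9 2-[2,4-bis(methoxymethoxy)phenyl]-5-hydroxy-7-methoxy-3-(3-methylbut-2-enyl)chromen-4-one; 10 3-bromo-3-methylbutan-2-one
Product: 11 2-[2,4-bis(methoxymethoxy)phenyl]-7-methoxy-5-[(2-methyl-3-oxobutan-2-yl)oxy]-3-(3-methylbut-2-enyl)chromen-4-one
Conditions: Cs2CO3 (3 equiv), 10 (3 equiv, in portions), DMF, 50 °C
Reagents that add atoms: none
Why: Williamson ether synthesis with a tertiary α-bromo ketone; the adjacent carbonyl activates the tertiary carbon toward substitution by phenoxide, as in the alkylation of phenols with 2-bromoisobutyrates. Cs2CO3 in DMF gives a loosely paired 5-phenoxide, the only free hydroxyl in 9.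

**Step 7**
Reactants: 11 2-[2,4-bis(methoxymethoxy)phenyl]-7-methoxy-5-[(2-methyl-3-oxobutan-2-yl)oxy]-3-(3-methylbut-2-enyl)chromen-4-one
Product: 12 2-[2,4-bis(methoxymethoxy)phenyl]-5-{[3-(tert-butyldimethylsilyloxy)-2-methylbut-3-en-2-yl]oxy}-7-methoxy-3-(3-methylbut-2-enyl)chromen-4-one
Conditions: tert-butyldimethylsilyl trifluoromethanesulfonate (1.5 equiv), Et3N (3 equiv), CH2Cl2, −78 → 0 °C; cold aq NaHCO3; Et3N-deactivated silica
Reagents that add atoms: tert-butyldimethylsilyl trifluoromethanesulfonate, CC(C)(C)[Si](C)(C)OS(=O)(=O)C(F)(F)F
Why: Soft enolisation and O-silylation of a ketone; only the methyl side bears α-hydrogens, so a single silyl enol ether can form, and the chromone carbonyl cannot enolise.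

**Step 8**
Reactants: 12 2-[2,4-bis(methoxymethoxy)phenyl]-5-{[3-(tert-butyldimethylsilyloxy)-2-methylbut-3-en-2-yl]oxy}-7-methoxy-3-(3-methylbut-2-enyl)chromen-4-one
Product: 14 2-[2,4-bis(methoxymethoxy)phenyl]-6-[2-(tert-butyldimethylsilyloxy)-3-methylbut-2-enyl]-5-hydroxy-7-methoxy-3-(3-methylbut-2-enyl)chromen-4-one, via 6H-cyclohexadienone 13 (not isolated)
Conditions: degassed o-xylene, 2,6-lutidine (0.2 equiv), 130 °C, sealed tube, base-washed glass
Reagents that add atoms: none
Why: Proposed new method: on heating, the bond from the C5 oxygen to the quaternary carbon should break while the terminal methylene of the 2-siloxyallyl unit bonds to C6, a concerted suprafacial [3,3] shift through a six-membered chair-like array (O5, C5, C6, CH2, C(OSi), CMe2); the resulting 6H-cyclohexadienone 13 should enolise at once to the C5 phenol, which locks into the hydrogen bond with the C4 carbonyl and makes the sequence irreversible. The closest known reactions are the aromatic Claisen rearrangements of 1,1-dimethylallyl aryl ethers, which deliver a prenyl group to the ortho carbon, and of 2-chloroallyl aryl ethers, which show that a heteroatom on the central allyl carbon is tolerated; an enol silyl ether in that position has not been used. No ring is closed and no stereocentre survives: C6 of 13 is stereogenic only until tautomerisation, and the new enol ether carries two identical methyl groups and so has no geometry. The step needs ortho over para migration and [3,3] shift over fragmentation. C6 is the only ortho carbon bearing hydrogen (the other is the ring-fusion carbon C4a), and a para product at C8 would require a second shift through the hindered dimethyl terminus, which enolisation should outrun. The gem-dimethyl group weakens the breaking C–O bond, which should offset the retarding effect expected from a donor on the central allyl carbon. A non-polar solvent, a trace of hindered base and base-washed glass are chosen to suppress ionisation of the tertiary ether and protodesilylation.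

**Step 9**
Reactants: 14 2-[2,4-bis(methoxymethoxy)phenyl]-6-[2-(tert-butyldimethylsilyloxy)-3-methylbut-2-enyl]-5-hydroxy-7-methoxy-3-(3-methylbut-2-enyl)chromen-4-one
Product: 16 2-(2,4-dihydroxyphenyl)-5-hydroxy-7-methoxy-6-(3-methyl-2-oxobutyl)-3-(3-methylbut-2-enyl)chromen-4-one, via methoxymethyl-protected ketone 15 (not isolated)
Conditions: 2 M aq HCl, MeOH/THF, rt → 40 °C
Reagents that add atoms: none
Why: Acid hydrolysis of the silyl enol ether (protonation at the dimethyl-substituted carbon, then loss of silanol) followed by acetal cleavage of both methoxymethyl ethers; dilute acid near room temperature should leave the prenyl alkene and the C7 methyl ether alone, and the hydrogen bond to the C4 carbonyl holds the 5-hydroxyl back from condensing with the new ketone.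

## Compound list

1 | 2,4-dihydroxybenzoic acid | OC(=O)c1ccc(O)cc1O | starting material
2 | methoxymethyl 2,4-bis(methoxymethoxy)benzoate | COCOC(=O)c1ccc(OCOC)cc1OCOC | intermediate
3 | 2,4-bis(methoxymethoxy)benzoic acid | OC(=O)c1ccc(OCOC)cc1OCOC | intermediate
4 | 1-(2,6-dihydroxy-4-methoxyphenyl)ethanone | COc1cc(O)c(C(C)=O)c(O)c1 | starting material
5 | 1-bromo-3-methylbut-2-ene | CC(C)=CCBr | starting material
6 | 1-(2,6-dihydroxy-4-methoxyphenyl)-5-methylhex-4-en-1-one | COc1cc(O)c(C(=O)CCC=C(C)C)c(O)c1 | intermediate
7 | [2,4-bis(methoxymethoxy)phenyl](imidazol-1-yl)methanone | O=C(c1ccc(OCOC)cc1OCOC)n1ccnc1 | intermediate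
8 | 1-[2,4-bis(methoxymethoxy)phenyl]-3-(2,6-dihydroxy-4-methoxyphenyl)-2-(3-methylbut-2-enyl)propane-1,3-dione (racemic) | COc1cc(O)c(C(=O)C(CC=C(C)C)C(=O)c2ccc(OCOC)cc2OCOC)c(O)c1 | intermediate
9 | 2-[2,4-bis(methoxymethoxy)phenyl]-5-hydroxy-7-methoxy-3-(3-methylbut-2-enyl)chromen-4-one | COc1cc(O)c2c(c1)oc(-c1ccc(OCOC)cc1OCOC)c(CC=C(C)C)c2=O | intermediate
10 | 3-bromo-3-methylbutan-2-one | CC(=O)C(C)(C)Br | starting material
11 | 2-[2,4-bis(methoxymethoxy)phenyl]-7-methoxy-5-[(2-methyl-3-oxobutan-2-yl)oxy]-3-(3-methylbut-2-enyl)chromen-4-one | COc1cc(OC(C)(C)C(C)=O)c2c(c1)oc(-c1ccc(OCOC)cc1OCOC)c(CC=C(C)C)c2=O | intermediate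
12 | 2-[2,4-bis(methoxymethoxy)phenyl]-5-{[3-(tert-butyldimethylsilyloxy)-2-methylbut-3-en-2-yl]oxy}-7-methoxy-3-(3-methylbut-2-enyl)chromen-4-one | COc1cc(OC(C)(C)C(=C)O[Si](C)(C)C(C)(C)C)c2c(c1)oc(-c1ccc(OCOC)cc1OCOC)c(CC=C(C)C)c2=O | intermediate
13 | 2-[2,4-bis(methoxymethoxy)phenyl]-6-[2-(tert-butyldimethylsilyloxy)-3-methylbut-2-enyl]-7-methoxy-3-(3-methylbut-2-enyl)-6H-chromene-4,5-dione (racemic, transient) | COC1=CC2=C(C(=O)C1CC(O[Si](C)(C)C(C)(C)C)=C(C)C)C(=O)C(CC=C(C)C)=C(c3ccc(OCOC)cc3OCOC)O2 | intermediate
14 | 2-[2,4-bis(methoxymethoxy)phenyl]-6-[2-(tert-butyldimethylsilyloxy)-3-methylbut-2-enyl]-5-hydroxy-7-methoxy-3-(3-methylbut-2-enyl)chromen-4-one | COc1cc2oc(-c3ccc(OCOC)cc3OCOC)c(CC=C(C)C)c(=O)c2c(O)c1CC(O[Si](C)(C)C(C)(C)C)=C(C)C | intermediate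
15 | 2-[2,4-bis(methoxymethoxy)phenyl]-5-hydroxy-7-methoxy-6-(3-methyl-2-oxobutyl)-3-(3-methylbut-2-enyl)chromen-4-one | COc1cc2oc(-c3ccc(OCOC)cc3OCOC)c(CC=C(C)C)c(=O)c2c(O)c1CC(=O)C(C)C | intermediate
16 | 2-(2,4-dihydroxyphenyl)-5-hydroxy-7-methoxy-6-(3-methyl-2-oxobutyl)-3-(3-methylbut-2-enyl)chromen-4-one | COc1cc2oc(-c3ccc(O)cc3O)c(CC=C(C)C)c(=O)c2c(O)c1CC(=O)C(C)C | target

## Step count and least certain steps

Total: 9 steps. Longest linear sequence: 8 steps (steps 1, 2, 4, 5, 6, 7, 8, 9, from 1); the branch from 4 is 7 steps.

**Step 8 (key step).** The most likely failure is loss of the tertiary allyl unit before it can migrate, either by thermal elimination toward the methyl groups (returning the phenol 9 and a siloxydiene) or by ionisation of the C–O bond, because the siloxy group on the central carbon slows the concerted shift; protodesilylation of the enol ether is a second drain. Fallback, from 9 to 15: the chain would be delivered from the same oxygen by a [2,3] instead of a [3,3] shift, the sulfonium-ylide ortho-alkylation of phenols (Gassman type). 3-Methyl-1-(methylsulfanyl)butan-2-one F1, made from 1-bromo-3-methylbutan-2-one and NaSMe, would be activated with N-chlorosuccinimide in CH2Cl2 at −78 °C and the chlorosulfonium salt captured by the 5-hydroxyl of 9. Et3N would then form the ylide, which rearranges to C6 to give the racemic 6-[3-methyl-1-(methylsulfanyl)-2-oxobutyl]flavone F2. Reductive desulfurisation with SmI2 in THF/MeOH at −78 °C would give 15, which rejoins the route at the methoxymethyl removal of step 9.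

**Step 6.** Elimination of HBr from 10 can consume the electrophile faster than the hindered, chelated phenoxide substitutes it, and the phenoxide may then add in conjugate fashion to the resulting enone to give an isomeric primary ether. Fallback, from 6 to 11: the ether would be made before ring C exists, when the hydroxyl is not held in a rigid peri chelate. Mono-alkylation of 6 with 10 (K2CO3, DMF) would give 1-[2-hydroxy-4-methoxy-6-[(2-methyl-3-oxobutan-2-yl)oxy]phenyl]-5-methylhex-4-en-1-one F3. Esterification of the remaining hydroxyl with 3 (carbodiimide, 4-dimethylaminopyridine) would give the aryl ester F4, Baker–Venkataraman acyl shift (KOtBu, THF, 0 °C) the diketone F5, and cyclodehydration as in step 5 would give 11.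

**Step 5.** Partial loss of the 2'-methoxymethyl group in warm acetic acid would lower the yield and reopen ring closure from the ring B oxygen; incomplete dehydration of the hemiketal is the other risk. Fallback, from 8 to 9: the protecting groups would be given up deliberately. HCl in MeOH (rt first so that ring closure precedes acetal cleavage, then 45 °C) would give 2-(2,4-dihydroxyphenyl)-5-hydroxy-7-methoxy-3-(3-methylbut-2-enyl)chromen-4-one F6. The two ring B phenols would then be re-protected selectively with chloromethyl methyl ether and i-Pr2NEt in CH2Cl2, the chelated 5-hydroxyl staying free, to return to 9.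

**Step 9.** Over-reaction in acid is the concern: condensation of the 5-hydroxyl with the new ketone to a furan, or acid-promoted hydration or cyclisation of the prenyl group while the methoxymethyl ethers are still being cleaved. Fallback, from 11 to 16: the ring B protection would be changed so that the final unmasking needs fluoride instead of acid. The methoxymethyl ethers would be removed from 11 (HCl, MeOH), where no keto-phenol is yet present, to give the diphenol F7. Excess silyl triflate and Et3N would silylate both phenols and the ketone to the tris-silyl ether F8, and the rearrangement of step 8 would give F9. Buffered fluoride (Bu4NF, AcOH, THF, 0 °C) would then release 16 directly.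

**Step 3.** Proton exchange between the product enolate and unreacted polyanion can lead to double prenylation, and the poorly soluble trianion may react sluggishly or on oxygen. Fallback, from 4 and 7 to 8: the order would be reversed. The polyanion of 4 would be acylated with 7 to give 1-[2,4-bis(methoxymethoxy)phenyl]-3-(2,6-dihydroxy-4-methoxyphenyl)propane-1,3-dione F10, whose doubly activated carbon would then be prenylated with 5 (K2CO3, acetone, rt) to give 8.

## Further compounds

F1 | step 8 | 3-methyl-1-(methylsulfanyl)butan-2-one | CSCC(=O)C(C)C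
F2 | step 8 | 2-[2,4-bis(methoxymethoxy)phenyl]-5-hydroxy-7-methoxy-6-[3-methyl-1-(methylsulfanyl)-2-oxobutyl]-3-(3-methylbut-2-enyl)chromen-4-one (racemic) | COc1cc2oc(-c3ccc(OCOC)cc3OCOC)c(CC=C(C)C)c(=O)c2c(O)c1C(SC)C(=O)C(C)C
F3 | step 6 | 1-[2-hydroxy-4-methoxy-6-[(2-methyl-3-oxobutan-2-yl)oxy]phenyl]-5-methylhex-4-en-1-one | COc1cc(O)c(C(=O)CCC=C(C)C)c(OC(C)(C)C(C)=O)c1
F4 | step 6 | 5-methoxy-2-(5-methylhex-4-enoyl)-3-[(2-methyl-3-oxobutan-2-yl)oxy]phenyl 2,4-bis(methoxymethoxy)benzoate | COc1cc(OC(=O)c2ccc(OCOC)cc2OCOC)c(C(=O)CCC=C(C)C)c(OC(C)(C)C(C)=O)c1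
F5 | step 6 | 1-[2,4-bis(methoxymethoxy)phenyl]-3-[2-hydroxy-4-methoxy-6-[(2-methyl-3-oxobutan-2-yl)oxy]phenyl]-2-(3-methylbut-2-enyl)propane-1,3-dione (racemic) | COc1cc(O)c(C(=O)C(CC=C(C)C)C(=O)c2ccc(OCOC)cc2OCOC)c(OC(C)(C)C(C)=O)c1
F6 | step 5 | 2-(2,4-dihydroxyphenyl)-5-hydroxy-7-methoxy-3-(3-methylbut-2-enyl)chromen-4-one | COc1cc(O)c2c(c1)oc(-c1ccc(O)cc1O)c(CC=C(C)C)c2=O
F7 | step 9 | 2-(2,4-dihydroxyphenyl)-7-methoxy-5-[(2-methyl-3-oxobutan-2-yl)oxy]-3-(3-methylbut-2-enyl)chromen-4-one | COc1cc(OC(C)(C)C(C)=O)c2c(c1)oc(-c1ccc(O)cc1O)c(CC=C(C)C)c2=O
F8 | step 9 | 2-[2,4-bis(tert-butyldimethylsilyloxy)phenyl]-5-{[3-(tert-butyldimethylsilyloxy)-2-methylbut-3-en-2-yl]oxy}-7-methoxy-3-(3-methylbut-2-enyl)chromen-4-one | COc1cc(OC(C)(C)C(=C)O[Si](C)(C)C(C)(C)C)c2c(c1)oc(-c1ccc(O[Si](C)(C)C(C)(C)C)cc1O[Si](C)(C)C(C)(C)C)c(CC=C(C)C)c2=O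
F9 | step 9 | 2-[2,4-bis(tert-butyldimethylsilyloxy)phenyl]-6-[2-(tert-butyldimethylsilyloxy)-3-methylbut-2-enyl]-5-hydroxy-7-methoxy-3-(3-methylbut-2-enyl)chromen-4-one | COc1cc2oc(-c3ccc(O[Si](C)(C)C(C)(C)C)cc3O[Si](C)(C)C(C)(C)C)c(CC=C(C)C)c(=O)c2c(O)c1CC(O[Si](C)(C)C(C)(C)C)=C(C)C
F10 | step 3 | 1-[2,4-bis(methoxymethoxy)phenyl]-3-(2,6-dihydroxy-4-methoxyphenyl)propane-1,3-dione | COc1cc(O)c(C(=O)CC(=O)c2ccc(OCOC)cc2OCOC)c(O)c1
A1 | alternative 1 | 2-ethynyl-5,7-dimethoxy-3-(3-methylbut-2-enyl)-6-[(2-isopropyl-1,3-dioxolan-2-yl)methyl]chromen-4-one | COc1cc2oc(C#C)c(CC=C(C)C)c(=O)c2c(OC)c1CC4(C(C)C)OCCO4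
A2 | alternative 1 | 1-methoxy-1,3-bis(trimethylsilyloxy)buta-1,3-diene | COC(O[Si](C)(C)C)=CC(=C)O[Si](C)(C)C
A3 | alternative 1 | 2-(2,4-dihydroxyphenyl)-5,7-dimethoxy-3-(3-methylbut-2-enyl)-6-[(2-isopropyl-1,3-dioxolan-2-yl)methyl]chromen-4-one | COc1cc2oc(-c3ccc(O)cc3O)c(CC=C(C)C)c(=O)c2c(OC)c1CC4(C(C)C)OCCO4
A4 | alternative 2 | 2-[2,4-bis(methoxymethoxy)phenyl]-6-(2-diazoacetyl)-3-(3-methylbut-2-enyl)pyran-4-one | [N-]=[N+]=CC(=O)c1cc(=O)c(CC=C(C)C)c(-c2ccc(OCOC)cc2OCOC)o1
A5 | alternative 2 | triisopropyl{[3-(2-isopropyl-1,3-dioxolan-2-yl)prop-1-yn-1-yl]oxy}silane | CC(C)[Si](OC#CCC1(C(C)C)OCCO1)(C(C)C)C(C)C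
A6 | alternative 2 | 2-[2,4-bis(methoxymethoxy)phenyl]-5-hydroxy-3-(3-methylbut-2-enyl)-6-[(2-isopropyl-1,3-dioxolan-2-yl)methyl]-7-(triisopropylsilyloxy)chromen-4-one | CC(C)[Si](Oc1cc2oc(-c3ccc(OCOC)cc3OCOC)c(CC=C(C)C)c(=O)c2c(O)c1CC4(C(C)C)OCCO4)(C(C)C)C(C)C
A7 | alternative 3 | 3,5-dimethoxy-4-[(2-isopropyl-1,3-dioxolan-2-yl)methyl]-2-[5-methyl-2-(triphenyl-λ5-phosphanylidene)hex-4-enoyl]phenyl 2,4-bis(methoxymethoxy)benzoate | COc1cc(OC(=O)c2ccc(OCOC)cc2OCOC)c(C(=O)C(CC=C(C)C)=P(c2ccccc2)(c2ccccc2)c2ccccc2)c(OC)c1CC4(C(C)C)OCCO4
A8 | alternative 3 | 2-[2,4-bis(methoxymethoxy)phenyl]-5,7-dimethoxy-3-(3-methylbut-2-enyl)-6-[(2-isopropyl-1,3-dioxolan-2-yl)methyl]chromen-4-one | COc1cc2oc(-c3ccc(OCOC)cc3OCOC)c(CC=C(C)C)c(=O)c2c(OC)c1CC4(C(C)C)OCCO4
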